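Decide first which given number you must know well. Count everything as a fraction of the free monomer charged.

all flasks: initiator 0.43 mol%

|  | free monomer | transfer agent | capture agent | remark | time |
|---|---|---|---|---|---|
| south | 0.010 M | 3 mM | 3 mM | the very flask that is asked about, followed so far |  |
| north-east | 0.015 M | 3 mM | 3 mM | run made earlier |  |
| flask | 0.010 M | 3.00 mM | 3.00 mM |  | 3.0 min |

- south (time / s: monomer in chains / %, free monomer / %, isomer of the product / %): 10.0: 9.1, 90.1, 1.0; 15.0: 9.3, 88.9, 1.1
- north-east (time / s: monomer in chains / %, free monomer / %, isomer of the product / %): 15.0: 12.6, 85.2, 2.2; 40.0: 10.2, 84.7, 4.9; 80.0: 7.8, 84.0, 6.7; 120: 6.8, 84.8, 8.0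

(scatter of a reading: 0.5 percentage points)

- candidate steps: free monomer + initiator -> living end + monomer in chains; free monomer + living end -> monomer in chains + living end; living end + transfer agent -> dead chain; monomer in chains <-> isomer of the product; living end + capture agent -> trapped intermediate

1. concentration of monomer in chains at 3.0 min, in M
2. concentration of free monomer at 3.0 min, in M
3. concentration of isomer of the product at 3.0 min, in M

Take the time first. In the north-east run free monomer reads 85.2% at 15.0 s and 84.8% at 120 s, with a scatter of 0.5 percentage points. So in the north-east run the burst is over by the first reading. Control then passes to the exchange between monomer in chains and isomer of the product, which tends to thermodynamic control. That exchange moves the split, not the amount taken.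

So take the split next. In the north-east run isomer over chains reads 1.18 at 120 s and is still climbing. A higher ratio lowers the chains, but the free monomer stays put.

The numbers to know well are the initiator and capture agent charges: my reckoning gets the amount taken from them. Both runs held transfer agent and capture agent at equal charges, so the readings cannot say which one ends the living ends. I lay it on the capture agent.

depth D = ln(charge / stalled free monomer) = 0.166 (north-east)

load r = initiator charge / capture agent charge = 0.02150

g = D / r = 7.74

Call g the burst gain: depth won per unit of load.

this flask: r = 0.01433, D = g r = 0.111

free monomer = exp(−D) = 89.5%, taken = 10.5%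

The south readings of free monomer average 89.5%. My split gives chains 4.82% and isomer 5.68%.

The forecast sees “a fast burst that stops” and gives chains 4.30%, free monomer 89.5% and isomer 6.10%, with more isomer per chain than mine.

At 3.0 min the flask gives 4.66 × 10⁻⁴ M in chains, 0.00895 M free monomer and 5.83 × 10⁻⁴ M isomer, which is chains 4.66%, free monomer 89.5% and isomer 5.83% of the charge.

    free monomer + initiator → living end + monomer in chains (k = 204 M⁻¹ s⁻¹)
    free monomer + living end → monomer in chains + living end, rate k2*[living end]*[free monomer] (k = 2810 M⁻¹ s⁻¹)
    living end + transfer agent → dead chain (kL = 1.11 M⁻¹ s⁻¹)
    monomer in chains ⇌ isomer of the product (K = 1.30, k = 0.0129 s⁻¹)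
    living end + capture agent → trapped intermediate (k = 380 M⁻¹ s⁻¹)

The forecast held within its margins. Chains and isomer together make 10.5%, against 10.5% taken by the burst gain. Now raise the capture agent to 0.0051 M, with the rest of the recipe held. The load falls to 0.008431, so the depth is 0.0652 and free monomer should stall at 93.7%. That neighbour flask stands at 93.5% free monomer, 2.87% chains and 3.60% isomer.

Readings and results stem from a simulated flask with constants of no real substance; scatter was added.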